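## Structural features

The target (C25H30O6, no stereocentres) is an isocoumarin in which benzenoid ring A (C4a, C5, C6, C7, C8, C8a) is fused to the enol-lactone ring B (C1, O2, C3, C4), and C3 carries a pentyl chain. Ring A has a free hydroxyl on C6 and, on C8, an ether oxygen that joins it to ring C, a benzene ring with hydroxyls on C2' and C4' and a second pentyl chain on C6'. This ether oxygen is crowded on both sides, because on ring A it lies peri to the lactone carbonyl C1 and on ring C it sits between the C2' oxygen and the C6' pentyl group, so a direct aryl–aryl ether coupling would have to join a chelated, deactivated phenol to a doubly ortho-substituted partner; the C8–O–C1' bond is the real difficulty. The fragile element is ring B: alkoxide or hydroxide opens the enol lactone, the opened keto ester can go on to acylate on carbon, and C4, C5 and C7 are open to electrophilic halogen. Of the three phenolic oxygens only O6 has to be told apart, because O8 is marked by its hydrogen bond to C1=O and the two oxygens of ring C can be created as carbonyls. The three contiguous stereocentres that arise on the way (C5', C6', C1') stand next to one another on ring C and vanish when that ring becomes aromatic. The key step uses the fact that ring C is 5-pentylresorcinol with one extra oxygen on C1': C2' and C3' map onto an acetyl group, C4' and C5' onto a malonate, C6' onto the β-carbon and C1' onto the α-carbon of an enone, so the hindered ether can be made at C1' while that carbon is still part of an open chain.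

## Logic of the disconnections

16 ⇒ 15. Only the O6–CH3 bond is added back. O6 must be masked from the moment O8 is functionalized. A methyl ether is kept because it survives every later step and, as a donor para to C8a, lowers the electrophilicity of C1 during the base-mediated steps. The gain is a precursor in which no second phenol of ring A competes. The demand is a dealkylation that spares a diaryl ether and an enol lactone. It is placed last because only after aromatization is the C1'–O bond an aryl–aryl ether.

15 ⇒ 14. No skeletal bond is cut. Ring C is taken down to the cyclohexane-1,3-dione level, so that C2' and C4' are carbonyl carbons and C1' and C6' are sp3. A pentasubstituted benzene becomes a ring that carbonyl condensations can build, at the price of two adjacent transient stereocentres. The forward step must remove two hydrogens without halogenating rings A and C and without breaking the C1'–O bond, which at this stage is an alkyl aryl ether next to a ketone.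

14 ⇒ 12. The C5'–CO2Me bond is restored, the mark of a malonate origin, and C5' becomes the third contiguous stereocentre. Nothing is gained in size, but the ring now has the pattern of a Claisen product. The forward step must hydrolyse and decarboxylate a β-keto ester while ring B stays closed.

12 ⇒ 9 + 10. The bonds C5'–C6' and C3'–C4' are cut. This opens ring C into a three-carbon donor and an enone whose α-carbon already carries the ether oxygen, so the position of ether, both oxygens and pentyl group is fixed by connectivity alone. The forward step demands conjugate addition to a donor-substituted enone and a Claisen closure that is faster than any attack on the lactone. For that reason the annulation is planned with the anion of 10 preformed with NaH in an aprotic solvent and not with alcoholic alkoxide.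

9 ⇒ 7 + 8. The C1'=C6' double bond is cut by an olefination transform. A phosphonate on C1' makes that carbon the only possible site of condensation. A crossed aldol of an aryloxyacetone would instead leave the methyl group and the self-condensation of the aldehyde to compete. The gain is a six-carbon aldehyde and a small phosphonate. The demand is a base mild enough that the C1' carbanion does not acylate itself on C1.

7 ⇒ 5 + 6. The O8–C1' bond is cut. Carbenoid insertion into the O–H bond forms the hindered ether at an sp3 carbon under neutral conditions, with no phenoxide and no alkoxide near the lactone. The gain is a simple hydroxy-isocoumarin. The demand is that the hydrogen-bonded hydroxyl traps the carbenoid faster than the carbenoid decays.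

5 ⇒ 4. The O8–CH3 bond is restored. The two ether oxygens of 4 differ only in that O8 is peri to C1=O, and a chelating Lewis acid exploits exactly this difference. The gain is a symmetrically protected precursor. The demand is mono-cleavage.

4 ⇒ 3. The lactone bond C1–O2 is cut to a keto ester. This reduces ring B to an acyl side chain on a benzoate. The forward closure must go through oxygen and not through carbon, which points to acid catalysis.

3 ⇒ 1 + 2. The C3–C4 bond is cut between the benzylic carbon and the ketone carbon. Both fragments are simple, and the benzylic position of 1 is activated by the ortho ester. The forward step needs an acyl donor that stops at the ketone stage.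

## Other disconnections considered

Alternative 1: The cut removes both carbon arms of ring A, C4–C4a and C1–C8a. It leads back to 10 and to the 2-silylaryl triflate A2, 3-(2,4-dimethoxy-6-pentylphenoxy)-5-methoxy-2-(trimethylsilyl)phenyl trifluoromethanesulfonate, which already holds the diaryl ether. In the forward step CsF would release the aryne from A2 and the carbanion of 10 would add at C4a, the aryne carbon remote from the oxygen-bearing C8. The aryl anion at C8a would then add to an ester carbonyl and the four-membered alkoxide would fragment to the homophthalate A1, methyl 2-(2,4-dimethoxy-6-pentylphenoxy)-4-methoxy-6-(2-methoxy-2-oxoethyl)benzoate.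
- In its favour: two carbon–carbon bonds form in one operation, the regiochemistry is directed by the C8 oxygen, and the conditions are neutral fluoride conditions.
- Against it here: the hardest bond of the target must exist before the key step. It would have to come from an Ullmann-type coupling (CuI) of the phenol A3, 2,4-dimethoxy-6-pentylphenol, itself a pentasubstituted benzene, with a crowded aryl halide. A2 needs four contiguous substituents. Malonates are weaker partners than β-keto esters in such insertions, so simple α-arylation would compete. After A1, C3 and its pentyl chain must still be added by acylation, decarboxylation and lactonization, and three methyl ethers must be cleaved and not one.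
- Comparison: on structure the two plans are equal, since both fix the substitution pattern by connectivity. On mechanism the alternative is the better on one point, because no lactone is present while carbanions are about. On step economy it should be clearly longer, and ring C has to be made separately.

Alternative 2: The cut is C4a–C8a in ring A. The precursor is the open chain A5, methyl (3E)-3-(2,4-dimethoxy-6-pentylphenoxy)-5,7-dioxo-8-(2-pentyl-1,3-dioxolan-2-yl)oct-3-enoate, in which the C8 oxygen is held as an aryl enol ether. Mild base would remove a proton from the C8a methylene of A5, which is α to the ester and vinylogous to the C6 ketone. The carbanion would add to the C4a ketone, and dehydration with enolization would give the phenol A4, methyl 2-(2,4-dimethoxy-6-pentylphenoxy)-4-hydroxy-6-[(2-pentyl-1,3-dioxolan-2-yl)methyl]benzoate.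
- In its favour: ring A is aromatized by loss of water and needs no oxidant, which is better than the chosen plan on redox economy. The ether is again made at a non-aromatic carbon, by addition of A3 to an alkyne, so on that idea the two plans are equal.
- Against it here: in A5 the aryloxy group sits on the β-carbon of an enone and can be expelled by addition–elimination. In the chosen plan it sits on the α-carbon and cannot. The most acidic site of A5 is C5 between two ketones and not C8a, so other closures (Claisen onto the ester, aldol onto the other ketone) compete. The double bond must have the E geometry. The chain is long to make and unlikely to be stable. After A4 the ketal must be removed, ring B closed and three methyl ethers cleaved.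
- Comparison: on structure it is weaker, since regiochemistry depends on which enolate reacts. On mechanism it is milder in base strength but less certain. On step economy it is inferior.

Alternative 3: The cut is C1'–C6' in ring C. The precursor is the 4-pyranone A7, 6-methoxy-8-[(4-oxo-6-pentyl-4H-pyran-2-yl)methoxy]-3-pentyl-1H-isochromen-1-one, in which the pyranone hangs on O8 through a methylene group. Aqueous Ba(OH)2 would open the pyranone ring of A7 to an open-chain 1-aryloxy 2,4,6-triketone. Its aryloxymethylene carbon would add to the pentyl ketone and lose water to give A6, 8-(2,4-dihydroxy-6-pentylphenoxy)-6-methoxy-3-pentyl-1H-isochromen-1-one, which is identical with 15.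
- In its favour: ring C becomes aromatic by condensation, with no dehydrogenation and no transient stereocentres, which is better than the chosen plan. The ether of A7 is made by alkylating 5 with a primary, activated halide, which is at least the equal of the insertion of step 4. The endgame from A6 is the same single step.
- Against it here: hot aqueous hydroxide would hydrolyse ring B, and the aryloxymethylene carbanion can close a five-membered ring on C1 by acylation. The triketone has a second aldol mode, from the first methylene of the pentyl chain onto the C2' ketone, which would give an isomeric resorcinol. A7 itself, an unsymmetrical pyranone, must be built in several steps.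
- Comparison: on structure it is less secure, with two closure modes against one. On mechanism it exposes the lactone to the harshest conditions of all four plans. On step economy it is about equal to the chosen plan.

Key step: step 6

Remarks on the chemistry:
- 2 and 6 are taken as purchasable reagents.
- 9 is drawn as the Z isomer (pentyl cis to the aryloxy group), and 12 as one enantiomer of the 1,2-trans-2,3-trans racemate.
- 12 is written as its diketo tautomer but should exist mainly as an enol. Its stereodescriptors and those of 13 and 14 name the expected thermodynamic isomers.
- Locants C1'–C6' of ring C are used for the corresponding carbons of all precursors.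

## Steps

Step 1
Reactants: 1 methyl 2,4-dimethoxy-6-methylbenzoate; 2 N-methoxy-N-methylhexanamide
Product: 3 methyl 2,4-dimethoxy-6-(2-oxoheptyl)benzoate
Conditions: LiN(i-Pr)2 (1.3 equiv), THF, −78 °C; then 2, −78 to −20 °C; aq. NH4Cl
Reagents that add atoms: none
Why: Lateral (benzylic) lithiation of the ortho-toluate gives a stabilized anion that is acylated by the N-methoxy-N-methylamide; the chelated adduct releases the ketone only on work-up, so neither over-addition nor enolization of the product by the base should interfere.

Step 2
Reactants: 3 methyl 2,4-dimethoxy-6-(2-oxoheptyl)benzoate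
Product: 4 6,8-dimethoxy-3-pentyl-1H-isochromen-1-one
Conditions: TsOH·H2O (10 mol%), toluene, reflux
Reagents that add atoms: none
Why: Acid-catalysed enol lactonization (the enol oxygen of the ketone attacks the protonated ester, 6-exo-trig, with loss of methanol) should give the conjugated isocoumarin; acid is chosen over base because an enolate on the pentyl side could acylate on carbon and lead to a naphthalene-1,3-diol.

Step 3
Reactants: 4 6,8-dimethoxy-3-pentyl-1H-isochromen-1-one
Product: 5 8-hydroxy-6-methoxy-3-pentyl-1H-isochromen-1-one
Conditions: BCl3 (1.5 equiv), CH2Cl2, −78 to 0 °C; H2O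
Reagents that add atoms: none
Why: Chelation-controlled ether cleavage: BCl3 binds between the lactone carbonyl and the peri 8-methoxy oxygen and should remove only that methyl group, leaving the unchelated 6-methoxy group intact.

Step 4
Reactants: 5 8-hydroxy-6-methoxy-3-pentyl-1H-isochromen-1-one; 6 dimethyl (1-diazo-2-oxopropyl)phosphonate
Product: 7 racemic dimethyl {1-[(6-methoxy-1-oxo-3-pentyl-1H-isochromen-8-yl)oxy]-2-oxopropyl}phosphonate
Conditions: Rh2(OAc)4 (2 mol%), 1,2-dichloroethane, 80 °C, slow addition of 6
Reagents that add atoms: none
Why: Rhodium-carbenoid O–H insertion: the carbenoid formed from 6 with loss of N2 is trapped by the phenolic oxygen, and a proton shift gives the ether at the future C1' under neutral conditions that cannot open the lactone; the new stereocentre forms as a racemate and is destroyed in step 5.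

Step 5
Reactants: 7 racemic dimethyl {1-[(6-methoxy-1-oxo-3-pentyl-1H-isochromen-8-yl)oxy]-2-oxopropyl}phosphonate; 8 hexanal
Product: 9 (Z)-6-methoxy-8-[(2-oxonon-3-en-3-yl)oxy]-3-pentyl-1H-isochromen-1-one
Conditions: LiCl (1.5 equiv), i-Pr2NEt (1.3 equiv), 8 (1.5 equiv), MeCN, 0 °C to rt
Reagents that add atoms: none
Why: Horner–Wadsworth–Emmons olefination under LiCl/amine conditions: the phosphonate makes C1' the only nucleophilic carbon, so the double bond can form only between C1' and the aldehyde carbon (C6'); the pentyl group should end up trans to the acetyl group (the Z isomer), and any E isomer is equally usable in step 6.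

Step 6
Reactants: 9 (Z)-6-methoxy-8-[(2-oxonon-3-en-3-yl)oxy]-3-pentyl-1H-isochromen-1-one; 10 dimethyl malonate
Product: 12 racemic all-trans methyl 3-[(6-methoxy-1-oxo-3-pentyl-1H-isochromen-8-yl)oxy]-4,6-dioxo-2-pentylcyclohexane-1-carboxylate, via malonate Michael adduct 11 (not isolated)
Conditions: NaH (1.05 equiv), 10 (1.2 equiv), THF, 0 °C; then 9, rt to 60 °C; cold 1 M HCl
Reagents that add atoms: none
Why: Michael–Claisen annulation: NaCH(CO2Me)2 adds to C6', the β-carbon of the enone, which forms C5'–C6' and gives 11, whose malonate anion is the resting state. Proton transfer supplies a small share of the C3' methyl-ketone enolate, which attacks one malonate ester carbonyl in a 6-(enolendo)-exo-trig Claisen closure and forms C3'–C4'; the expelled methoxide is consumed at once by the acidic β-dicarbonyl product, which drives the sequence and keeps free alkoxide away from the lactone. The closest known reaction type is the annulation of alk-3-en-2-ones with malonates to 5-alkylcyclohexane-1,3-diones that underlies the usual preparation of 5-alkylresorcinols. C6' is set without control in the Michael step, while C1' and C5' are both enolizable under the conditions and should settle trans to the pentyl group with all three substituents equatorial; none of this matters in the end, because all three centres vanish on aromatization. The selectivity needed is chemoselectivity: conjugate and not carbonyl addition, and acylation of the C3' enolate by a malonate ester in preference to attack of any enolate or alkoxide on the lactone carbon C1. The first is secured by the soft, stabilized nucleophile; the second by the fact that only the C3'/C4' pairing gives a six-membered carbocycle, by the quaternary centre that attack of the C1' enolate on C1 would have to create, and by the 6-methoxy and 8-alkoxy donors that lower the electrophilicity of C1. The aryloxy group sits on the α-carbon of every enolate involved, so no β-elimination can expel it.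

Step 7
Reactants: 12 racemic all-trans methyl 3-[(6-methoxy-1-oxo-3-pentyl-1H-isochromen-8-yl)oxy]-4,6-dioxo-2-pentylcyclohexane-1-carboxylate
Product: 14 racemic trans-4-[(6-methoxy-1-oxo-3-pentyl-1H-isochromen-8-yl)oxy]-5-pentylcyclohexane-1,3-dione, via dioxo acid 13 (not isolated)
Conditions: AcOH/2 M aq. H2SO4 (3:1), 90 °C, N2
Reagents that add atoms: none
Why: Acid-catalysed hydrolysis of the β-keto ester and decarboxylation of the β-keto acid 13 through its cyclic hydrogen-bonded transition state; hot acetic acid with mineral acid is a medium in which enol lactones of this kind are formed, so ring B should stay closed or reclose if it was touched in step 6, and C1' can equilibrate to the trans isomer.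

Step 8
Reactants: 14 racemic trans-4-[(6-methoxy-1-oxo-3-pentyl-1H-isochromen-8-yl)oxy]-5-pentylcyclohexane-1,3-dione
Product: 15 8-(2,4-dihydroxy-6-pentylphenoxy)-6-methoxy-3-pentyl-1H-isochromen-1-one
Conditions: I2 (20 mol%), DMSO, 80 °C, N2
Reagents that add atoms: none
Why: Iodine-catalysed oxidative aromatization in DMSO: iodination of the enol at C5' (iodination at the other α-positions being reversible) and loss of HI give a cyclohexenedione that tautomerizes to the resorcinol, while DMSO reoxidizes HI to I2; the two remaining stereocentres disappear and the C1'–O bond becomes a robust diaryl ether.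

Step 9
Reactants: 15 8-(2,4-dihydroxy-6-pentylphenoxy)-6-methoxy-3-pentyl-1H-isochromen-1-one
Product: 16 8-(2,4-dihydroxy-6-pentylphenoxy)-6-hydroxy-3-pentyl-1H-isochromen-1-one (target, CNP0213708.0)
Conditions: BBr3 (5 equiv), CH2Cl2, −78 °C to rt; H2O
Reagents that add atoms: none
Why: Lewis-acid cleavage of the aryl methyl ether (bromide attacks the methyl group of the boron-complexed ether); diaryl ether, lactone and alkyl chains are inert to these conditions, and the step stands last because an alkyl aryl ether at C1' would not have survived it.

## Compound list

1 | methyl 2,4-dimethoxy-6-methylbenzoate | COC(=O)c1c(C)cc(OC)cc1OC | starting material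
2 | N-methoxy-N-methylhexanamide | CCCCCC(=O)N(C)OC | starting material
3 | methyl 2,4-dimethoxy-6-(2-oxoheptyl)benzoate | CCCCCC(=O)Cc1cc(OC)cc(OC)c1C(=O)OC | intermediate
4 | 6,8-dimethoxy-3-pentyl-1H-isochromen-1-one | CCCCCc1cc2cc(OC)cc(OC)c2c(=O)o1 | intermediate
5 | 8-hydroxy-6-methoxy-3-pentyl-1H-isochromen-1-one | CCCCCc1cc2cc(OC)cc(O)c2c(=O)o1 | intermediate
6 | dimethyl (1-diazo-2-oxopropyl)phosphonate | COP(=O)(OC)C(=[N+]=[N-])C(C)=O | starting material
7 | racemic dimethyl {1-[(6-methoxy-1-oxo-3-pentyl-1H-isochromen-8-yl)oxy]-2-oxopropyl}phosphonate | CCCCCc1cc2cc(OC)cc(OC(C(C)=O)P(=O)(OC)OC)c2c(=O)o1 | intermediate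
8 | hexanal | CCCCCC=O | starting material
9 | (Z)-6-methoxy-8-[(2-oxonon-3-en-3-yl)oxy]-3-pentyl-1H-isochromen-1-one | CCCCC/C=C(/C(C)=O)Oc1cc(OC)cc2cc(CCCCC)oc(=O)c12 | intermediate
10 | dimethyl malonate | COC(=O)CC(=O)OC | starting material
11 | dimethyl 2-{3-[(6-methoxy-1-oxo-3-pentyl-1H-isochromen-8-yl)oxy]-2-oxononan-4-yl}propanedioate (racemic mixture of diastereomers, not isolated) | CCCCCC(C(C(=O)OC)C(=O)OC)C(Oc1cc(OC)cc2cc(CCCCC)oc(=O)c12)C(C)=O | intermediate
12 | racemic all-trans (1,2-trans, 2,3-trans) methyl 3-[(6-methoxy-1-oxo-3-pentyl-1H-isochromen-8-yl)oxy]-4,6-dioxo-2-pentylcyclohexane-1-carboxylate (one enantiomer drawn, diketo tautomer) | COC(=O)[C@@H]1C(=O)CC(=O)[C@H](Oc2cc(OC)cc3cc(CCCCC)oc(=O)c23)[C@H]1CCCCC | intermediate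
13 | racemic all-trans 3-[(6-methoxy-1-oxo-3-pentyl-1H-isochromen-8-yl)oxy]-4,6-dioxo-2-pentylcyclohexane-1-carboxylic acid (one enantiomer drawn, not isolated) | OC(=O)[C@@H]1C(=O)CC(=O)[C@H](Oc2cc(OC)cc3cc(CCCCC)oc(=O)c23)[C@H]1CCCCC | intermediate
14 | racemic trans-4-[(6-methoxy-1-oxo-3-pentyl-1H-isochromen-8-yl)oxy]-5-pentylcyclohexane-1,3-dione (one enantiomer drawn) | O=C1CC(=O)[C@H](Oc2cc(OC)cc3cc(CCCCC)oc(=O)c23)[C@@H](CCCCC)C1 | intermediate
15 | 8-(2,4-dihydroxy-6-pentylphenoxy)-6-methoxy-3-pentyl-1H-isochromen-1-one | CCCCCc1cc2cc(OC)cc(Oc3c(O)cc(O)cc3CCCCC)c2c(=O)o1 | intermediate
16 | 8-(2,4-dihydroxy-6-pentylphenoxy)-6-hydroxy-3-pentyl-1H-isochromen-1-one | CCCCCc1cc2cc(O)cc(Oc3c(O)cc(O)cc3CCCCC)c2c(=O)o1 | target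

## Step count and least certain steps

Total step count: 9. Longest linear sequence: 9 steps (1 to 16); 2, 6, 8 and 10 are purchased and enter directly. Steps 1, 2, 3 and 9 are regarded as routine.

Step 6 (key step). The most likely failure is loss of the lactone while the annulation is still slow. The methoxide set free in the Claisen step could open ring B, or the C1' enolate formed first in the Michael step could acylate itself on C1 with closure of a five-membered ring. Either would gain ground if proton transfer to C3' is sluggish in the aprotic medium or if the donor-substituted enone reacts slowly. The fallback removes both the alkoxide and the acidic malonate position from the plan. It sets out from 9. A Mukaiyama–Michael addition of 1-(tert-butyldimethylsilyloxy)-1-methoxyethene (TiCl4, CH2Cl2, −78 °C; aqueous work-up) should form C5'–C6' under Lewis-acid activation of the enone and give methyl 4-[(6-methoxy-1-oxo-3-pentyl-1H-isochromen-8-yl)oxy]-5-oxo-3-pentylhexanoate F1 as a mixture of racemic diastereomers. LiN(SiMe3)2 (2.2 equiv, THF, −78 to 0 °C) should then take a proton from the unhindered C3' methyl group under kinetic control, and this enolate should close ring C on the only ester present (C3'–C4') while the mixture is still cold. The route is rejoined at 14, so that step 7 is not needed.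

Step 4. The carbenoid may be consumed by dimerization, by rearrangement or by addition to the C3=C4 enol double bond before the hydrogen-bonded, weakly nucleophilic 8-hydroxyl traps it. The fallback sets out from 5 and makes the enone without a phosphonate. Commercial (E)-non-3-en-2-one is epoxidized with H2O2/NaOH (Weitz–Scheffer epoxidation) to racemic trans-1-(3-pentyloxiran-2-yl)ethan-1-one F2. 5 and F2 are then heated with Cs2CO3 in DMF. The phenoxide should open the epoxide at the carbon next to the ketone with inversion, as phenols do with epoxy ketones in the preparation of 2-aryloxy enones. The resulting racemic 8-[(4-hydroxy-2-oxononan-3-yl)oxy]-6-methoxy-3-pentyl-1H-isochromen-1-one F3 should lose water in the same flask by an E1cB path. The route is rejoined at 9.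

Step 5. The fully substituted phosphonate carbanion may add to the aldehyde so slowly that acylation of the carbanion on the neighbouring lactone carbonyl takes over. The fallback sets out from 5. Williamson alkylation with chloroacetone (K2CO3, KI, acetone, reflux) should give 6-methoxy-8-(2-oxopropoxy)-3-pentyl-1H-isochromen-1-one F4. F4 is then condensed with 8 under piperidinium acetate catalysis in toluene with removal of water and slow addition of the aldehyde. The aryloxymethylene carbon is the more acidic α-position and leads to the conjugated product. Regiochemistry and self-condensation of 8 are less secure than in the phosphonate route, which is why this is the reserve. The route is rejoined at 9.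

Step 7. Long heating in acid may be needed to hydrolyse the hindered ester. During that time ring B could be hydrolysed, or the aryloxy ketone could cyclodehydrate onto C7 of ring A to a benzofuran. The fallback changes the ester and not the acid strength. It sets out from 9, which is annulated as in step 6 but with tert-butyl methyl malonate. The Michael adduct, tert-butyl methyl 2-{3-[(6-methoxy-1-oxo-3-pentyl-1H-isochromen-8-yl)oxy]-2-oxononan-4-yl}propanedioate F5, is not isolated. Its Claisen closure should take place on the less hindered methyl ester and give racemic all-trans tert-butyl 3-[(6-methoxy-1-oxo-3-pentyl-1H-isochromen-8-yl)oxy]-4,6-dioxo-2-pentylcyclohexane-1-carboxylate F6. CF3CO2H in CH2Cl2 at room temperature should cleave the tert-butyl ester to 13, which should decarboxylate on gentle warming (40 °C). The route is rejoined at 14.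

Step 8. Iodine may be diverted into iodination of the electron-rich rings or into oxygenation next to a carbonyl, or HI may cleave the alkyl aryl ether at C1' before aromatization is complete. The fallback avoids halogen. It sets out from 14, which is converted with Me3SiOTf/Et3N (CH2Cl2, 0 °C) into racemic trans-6-methoxy-3-pentyl-8-{[6-pentyl-2,4-bis(trimethylsilyloxy)cyclohexa-2,4-dien-1-yl]oxy}-1H-isochromen-1-one F7. After filtration, the cyclohexadiene is dehydrogenated with DDQ in toluene at 0 °C to rt to 8-[6-pentyl-2,4-bis(trimethylsilyloxy)phenoxy]-6-methoxy-3-pentyl-1H-isochromen-1-one F8. Dilute aqueous HCl in THF removes the silyl groups, and the route is rejoined at 15.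

## Further compounds

F1 | step 6 | methyl 4-[(6-methoxy-1-oxo-3-pentyl-1H-isochromen-8-yl)oxy]-5-oxo-3-pentylhexanoate (mixture of racemic diastereomers) | CCCCCC(CC(=O)OC)C(Oc1cc(OC)cc2cc(CCCCC)oc(=O)c12)C(C)=O
F2 | step 4 | racemic trans-1-(3-pentyloxiran-2-yl)ethan-1-one (trans-3,4-epoxynonan-2-one, one enantiomer drawn) | CCCCC[C@@H]1O[C@H]1C(C)=O
F3 | step 4 | racemic (3S*,4S*)-8-[(4-hydroxy-2-oxononan-3-yl)oxy]-6-methoxy-3-pentyl-1H-isochromen-1-one (one enantiomer drawn, not isolated) | CCCCC[C@H](O)[C@H](Oc1cc(OC)cc2cc(CCCCC)oc(=O)c12)C(C)=O
F4 | step 5 | 6-methoxy-8-(2-oxopropoxy)-3-pentyl-1H-isochromen-1-one | CCCCCc1cc2cc(OC)cc(OCC(C)=O)c2c(=O)o1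
F5 | step 7 | tert-butyl methyl 2-{3-[(6-methoxy-1-oxo-3-pentyl-1H-isochromen-8-yl)oxy]-2-oxononan-4-yl}propanedioate (mixture of racemic diastereomers, not isolated) | CCCCCC(C(C(=O)OC)C(=O)OC(C)(C)C)C(Oc1cc(OC)cc2cc(CCCCC)oc(=O)c12)C(C)=O
F6 | step 7 | racemic all-trans tert-butyl 3-[(6-methoxy-1-oxo-3-pentyl-1H-isochromen-8-yl)oxy]-4,6-dioxo-2-pentylcyclohexane-1-carboxylate (one enantiomer drawn) | CC(C)(C)OC(=O)[C@@H]1C(=O)CC(=O)[C@H](Oc2cc(OC)cc3cc(CCCCC)oc(=O)c23)[C@H]1CCCCC
F7 | step 8 | racemic trans-6-methoxy-3-pentyl-8-{[6-pentyl-2,4-bis(trimethylsilyloxy)cyclohexa-2,4-dien-1-yl]oxy}-1H-isochromen-1-one (one enantiomer drawn) | CCCCC[C@H]1C=C(O[Si](C)(C)C)C=C(O[Si](C)(C)C)[C@@H]1Oc1cc(OC)cc2cc(CCCCC)oc(=O)c12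
F8 | step 8 | 8-[6-pentyl-2,4-bis(trimethylsilyloxy)phenoxy]-6-methoxy-3-pentyl-1H-isochromen-1-one | CCCCCc1cc2cc(OC)cc(Oc3c(O[Si](C)(C)C)cc(O[Si](C)(C)C)cc3CCCCC)c2c(=O)o1
A1 | alternative 1 | methyl 2-(2,4-dimethoxy-6-pentylphenoxy)-4-methoxy-6-(2-methoxy-2-oxoethyl)benzoate | COC(=O)Cc1cc(OC)cc(Oc2c(OC)cc(OC)cc2CCCCC)c1C(=O)OC
A2 | alternative 1 | 3-(2,4-dimethoxy-6-pentylphenoxy)-5-methoxy-2-(trimethylsilyl)phenyl trifluoromethanesulfonate | CCCCCc1cc(OC)cc(OC)c1Oc1cc(OC)cc(OS(=O)(=O)C(F)(F)F)c1[Si](C)(C)C
A3 | alternative 1 | 2,4-dimethoxy-6-pentylphenol | CCCCCc1cc(OC)cc(OC)c1O
A4 | alternative 2 | methyl 2-(2,4-dimethoxy-6-pentylphenoxy)-4-hydroxy-6-[(2-pentyl-1,3-dioxolan-2-yl)methyl]benzoate | COC(=O)c1c(CC2(CCCCC)OCCO2)cc(O)cc1Oc1c(OC)cc(OC)cc1CCCCC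
A5 | alternative 2 | methyl (3E)-3-(2,4-dimethoxy-6-pentylphenoxy)-5,7-dioxo-8-(2-pentyl-1,3-dioxolan-2-yl)oct-3-enoate | COC(=O)C/C(Oc1c(OC)cc(OC)cc1CCCCC)=C\C(=O)CC(=O)CC1(CCCCC)OCCO1
A6 | alternative 3 | 8-(2,4-dihydroxy-6-pentylphenoxy)-6-methoxy-3-pentyl-1H-isochromen-1-one (identical with 15) | CCCCCc1cc2cc(OC)cc(Oc3c(O)cc(O)cc3CCCCC)c2c(=O)o1
A7 | alternative 3 | 6-methoxy-8-[(4-oxo-6-pentyl-4H-pyran-2-yl)methoxy]-3-pentyl-1H-isochromen-1-one | CCCCCc1cc(=O)cc(COc2cc(OC)cc3cc(CCCCC)oc(=O)c23)o1
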